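**Retrosynthetic overview**
- Final deprotection: BCl3 frees the three isopropyl-masked hydroxyls of the 6-aryloxy flavone and leaves the C7 methyl ether of the 7-methoxy flavone untouched. Ring C of the 7-methoxy flavone is closed late, by aroylation of the polyanion of 2,6-dihydroxy-4-methoxyacetophenone with the benzoic acid of the 6-aryloxy flavone and acid cyclodehydration.
- Key disconnection: pyranone ring C of the 6-aryloxy flavone is cut at C4–C4a and O1–C2, giving symmetric phenol 7 and aroylacetate 11 (thermal phenol/β-ketoester condensation). Ring order: ring C of the 6-aryloxy flavone first, ring C of the 7-methoxy flavone last.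
- Feature: the diaryl-ether oxygen sits on C6 of ring A of the 6-aryloxy flavone, between the C5 and C7 oxygens, with C8 unsubstituted. In a 4-aryloxy-3,5-diisopropoxyphenol the two open ring carbons are equivalent, so annulation of the pyranone ring can only give the 6-aryloxy chromone, never the 8-aryloxy isomer.
- Phenol 7: 3,4,5-trihydroxybenzaldehyde is fully isopropylated and the central C4 ether is then cleaved selectively (direct 3,5-dialkylation is not feasible because the C4 hydroxyl is the most reactive). SNAr with methyl 4-fluorobenzoate and Baeyer–Villiger oxidation follow.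
- Ketoester 11: 4-hydroxyacetophenone is isopropylated and condensed with diethyl carbonate (Claisen).

Key step: step 7

Remark: phenoxides, carboxylates and enolates formed by simple deprotonation of a numbered compound are treated as forms of that compound and carry no number of their own. The target has no stereocentre.

**Step 1**
Reactants: 1 3,4,5-trihydroxybenzaldehyde
Product: 2 3,4,5-triisopropoxybenzaldehyde
Conditions: 2-bromopropane (excess), K2CO3, DMF, 70 °C
Reagents that add atoms: 2-bromopropane, CC(C)Br
Why: Williamson etherification of all three phenoxides, with excess secondary bromide making up for its loss to elimination, so no site selectivity is required at this stage.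

**Step 2**
Reactants: 2 3,4,5-triisopropoxybenzaldehyde
Product: 3 4-hydroxy-3,5-diisopropoxybenzaldehyde
Conditions: AlCl3 (1.5 equiv), CH2Cl2, 0 °C; then ice-water
Reagents that add atoms: none
Why: Lewis-acid ether cleavage should be selective for the central alkoxy group of a 1,2,3-trialkoxyarene, because the C4 isopropoxy group is twisted out of the ring plane by its two neighbours, can chelate AlCl3 with an adjacent oxygen and leaves as the phenoxide para to the formyl group, as in the known conversion of 3,4,5-trimethoxybenzaldehyde into syringaldehyde.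

**Step 3**
Reactants: 3 4-hydroxy-3,5-diisopropoxybenzaldehyde; 4 methyl 4-fluorobenzoate
Product: 5 methyl 4-(4-formyl-2,6-diisopropoxyphenoxy)benzoate
Conditions: Cs2CO3, 4 (2 equiv), dry DMSO, 120 °C
Reagents that add atoms: none
Why: Nucleophilic aromatic substitution (addition–elimination through a Meisenheimer intermediate) of the caesium phenoxide on the fluoride activated by the para ester, with dry DMSO and excess 4 offsetting the hindrance of the 2,6-dialkoxyphenoxide.

**Step 4**
Reactants: 5 methyl 4-(4-formyl-2,6-diisopropoxyphenoxy)benzoate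
Product: 7 methyl 4-(4-hydroxy-2,6-diisopropoxyphenoxy)benzoate, via aryl formate 6 (not isolated)
Conditions: mCPBA, CH2Cl2, 0 °C → rt; then cat. K2CO3, MeOH, 0 °C
Reagents that add atoms: mCPBA (3-chloroperoxybenzoic acid), OOC(=O)c1cccc(Cl)c1
Why: Baeyer–Villiger (Dakin-type) oxidation in which the oxygen-rich aryl group migrates in the Criegee adduct, as for 3,4,5-trialkoxy- and 4-aryloxybenzaldehydes, followed by methanolysis of the formate under conditions where exchange at the methyl benzoate is degenerate.

**Step 5**
Reactants: 8 4-hydroxyacetophenone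
Product: 9 4-isopropoxyacetophenone
Conditions: 2-bromopropane, K2CO3, DMF, 70 °C
Reagents that add atoms: 2-bromopropane, CC(C)Br
Why: Williamson etherification of an acidic para-acylphenol.

**Step 6**
Reactants: 9 4-isopropoxyacetophenone; 10 diethyl carbonate
Product: 11 ethyl 3-oxo-3-(4-isopropoxyphenyl)propanoate
Conditions: NaH (2.5 equiv), 10 (excess), toluene, 80 °C; then aq. HCl
Reagents that add atoms: none
Why: Crossed Claisen condensation of the ketone enolate with the non-enolisable carbonate, driven to completion by deprotonation of the β-ketoester formed.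

**Step 7**
Reactants: 7 methyl 4-(4-hydroxy-2,6-diisopropoxyphenoxy)benzoate; 11 ethyl 3-oxo-3-(4-isopropoxyphenyl)propanoate
Product: 14 methyl 4-{[5,7-diisopropoxy-2-(4-isopropoxyphenyl)-4-oxo-4H-chromen-6-yl]oxy}benzoate, via aroylketene 12 (not isolated), via C-acylated phenol 13 (not isolated)
Conditions: 11 (2 equiv), Ph2O, 240 °C, N2 sweep (EtOH and H2O distilled out), no acid or base
Reagents that add atoms: none
Why: On heating, 11 loses ethanol to aroylketene 12, whose O-acylation of the phenol is reversible at this temperature, so the ketene carbon should end up acylating 7 at the ring carbon ortho to the hydroxyl to give diketone 13 and form C4–C4a. The phenolic oxygen then adds to the aryl ketone of 13 and water is lost, forming O1–C2, so the pyranone ring of the 6-aryloxy flavone closes by a 6-exo-trig addition followed by dehydration. The closest known reaction type is the thermal Mentzer (Simonis-type) condensation of phloroglucinol-type phenols with aroylacetic esters to flavones. No stereocentre is formed. The step needs the aryloxy group to end on C6 and not C8, and this is secured by the symmetry of 7: its two open ring carbons are equivalent, each ortho to the hydroxyl, ortho to one isopropoxy group and para to the other, and after one acylation the ring is deactivated and has no free hydroxyl left. It also needs chromone and not 4-arylcoumarin formation, which the absence of acid secures because Pechmann-type attack on the ketone requires acid activation, while excess 11 covers loss of the ketene to self-condensation.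

**Step 8**
Reactants: 14 methyl 4-{[5,7-diisopropoxy-2-(4-isopropoxyphenyl)-4-oxo-4H-chromen-6-yl]oxy}benzoate
Product: 15 4-{[5,7-diisopropoxy-2-(4-isopropoxyphenyl)-4-oxo-4H-chromen-6-yl]oxy}benzoic acid
Conditions: LiOH (3 equiv), THF/MeOH/H2O, rt → 40 °C; then aq. HCl
Reagents that add atoms: lithium hydroxide, [Li+].[OH-]
Why: Ester saponification under mild conditions that the alkoxy-substituted chromone and the ethers tolerate, any reversible hydroxide addition at C2 being undone on acidification.

**Step 9**
Reactants: 15 4-{[5,7-diisopropoxy-2-(4-isopropoxyphenyl)-4-oxo-4H-chromen-6-yl]oxy}benzoic acid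
Product: 16 4-{[5,7-diisopropoxy-2-(4-isopropoxyphenyl)-4-oxo-4H-chromen-6-yl]oxy}benzoyl chloride
Conditions: (COCl)2, cat. DMF, CH2Cl2, 0 °C → rt; concentrated and used crude
Reagents that add atoms: oxalyl chloride, ClC(=O)C(=O)Cl
Why: Acid chloride formation through the Vilsmeier-type chloroiminium catalyst, under conditions that ethers and the chromone withstand.

**Step 10**
Reactants: 16 4-{[5,7-diisopropoxy-2-(4-isopropoxyphenyl)-4-oxo-4H-chromen-6-yl]oxy}benzoyl chloride; 17 2,6-dihydroxy-4-methoxyacetophenone
Product: 18 1-(2,6-dihydroxy-4-methoxyphenyl)-3-(4-{[5,7-diisopropoxy-2-(4-isopropoxyphenyl)-4-oxo-4H-chromen-6-yl]oxy}phenyl)propane-1,3-dione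
Conditions: 17 (1.3 equiv), LiN(SiMe3)2 (4 equiv per 17), THF, −78 → −10 °C; then 16 in THF, −78 °C → rt; aq. HCl
Reagents that add atoms: none
Why: Acylation of the lithium trianion of an ortho-hydroxyacetophenone by an aroyl chloride occurs at the enolate carbon, the most nucleophilic site, and gives the β-diketone directly (a polyanion equivalent of the Baker–Venkataraman sequence), the fourth equivalent of base taking up the more acidic diketone.

**Step 11**
Reactants: 18 1-(2,6-dihydroxy-4-methoxyphenyl)-3-(4-{[5,7-diisopropoxy-2-(4-isopropoxyphenyl)-4-oxo-4H-chromen-6-yl]oxy}phenyl)propane-1,3-dione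
Product: 19 6-{4-(5-hydroxy-7-methoxy-4-oxo-4H-chromen-2-yl)phenoxy}-5,7-diisopropoxy-2-(4-isopropoxyphenyl)-4H-chromen-4-one
Conditions: cat. H2SO4, AcOH, 90 °C
Reagents that add atoms: none
Why: Acid-catalysed cyclodehydration of the ortho-hydroxyaryl β-diketone closes ring C of the 7-methoxy flavone, either of the two equivalent hydroxyls giving the same 5-hydroxy-7-methoxychromone, and any partial loss of an isopropyl group is harmless because all three are removed in the next step.

**Step 12**
Reactants: 19 6-{4-(5-hydroxy-7-methoxy-4-oxo-4H-chromen-2-yl)phenoxy}-5,7-diisopropoxy-2-(4-isopropoxyphenyl)-4H-chromen-4-one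
Product: 20 neocryptomerin
Conditions: BCl3 (excess), CH2Cl2, −78 → 0 °C; then H2O
Reagents that add atoms: none
Why: BCl3 cleaves isopropyl aryl ethers through the boron-complexed ether and its secondary carbocation-like fragmentation, while the C7 methyl ether (primary, not peri to a carbonyl) and the diaryl ether should not be cleaved at low temperature.

**Compound list**
1 | 3,4,5-trihydroxybenzaldehyde | O=Cc1cc(O)c(O)c(O)c1 | starting material
2 | 3,4,5-triisopropoxybenzaldehyde | O=Cc1cc(OC(C)C)c(OC(C)C)c(OC(C)C)c1 | intermediate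
3 | 4-hydroxy-3,5-diisopropoxybenzaldehyde | O=Cc1cc(OC(C)C)c(O)c(OC(C)C)c1 | intermediate
4 | methyl 4-fluorobenzoate | COC(=O)c1ccc(F)cc1 | starting material
5 | methyl 4-(4-formyl-2,6-diisopropoxyphenoxy)benzoate | COC(=O)c1ccc(Oc2c(OC(C)C)cc(C=O)cc2OC(C)C)cc1 | intermediate
6 | methyl 4-[4-(formyloxy)-2,6-diisopropoxyphenoxy]benzoate (aryl formate) | COC(=O)c1ccc(Oc2c(OC(C)C)cc(OC=O)cc2OC(C)C)cc1 | intermediate
7 | methyl 4-(4-hydroxy-2,6-diisopropoxyphenoxy)benzoate | COC(=O)c1ccc(Oc2c(OC(C)C)cc(O)cc2OC(C)C)cc1 | intermediate
8 | 4-hydroxyacetophenone | CC(=O)c1ccc(O)cc1 | starting material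
9 | 4-isopropoxyacetophenone | CC(=O)c1ccc(OC(C)C)cc1 | intermediate
10 | diethyl carbonate | CCOC(=O)OCC | starting material
11 | ethyl 3-oxo-3-(4-isopropoxyphenyl)propanoate | CCOC(=O)CC(=O)c1ccc(OC(C)C)cc1 | intermediate
12 | (4-isopropoxybenzoyl)ketene | CC(C)Oc1ccc(C(=O)C=C=O)cc1 | intermediate
13 | methyl 4-{4-hydroxy-2,6-diisopropoxy-3-[3-(4-isopropoxyphenyl)-3-oxopropanoyl]phenoxy}benzoate | COC(=O)c1ccc(Oc2c(OC(C)C)cc(O)c(C(=O)CC(=O)c3ccc(OC(C)C)cc3)c2OC(C)C)cc1 | intermediate
14 | methyl 4-{[5,7-diisopropoxy-2-(4-isopropoxyphenyl)-4-oxo-4H-chromen-6-yl]oxy}benzoate | COC(=O)c1ccc(Oc2c(OC(C)C)cc3oc(-c4ccc(OC(C)C)cc4)cc(=O)c3c2OC(C)C)cc1 | intermediate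
15 | 4-{[5,7-diisopropoxy-2-(4-isopropoxyphenyl)-4-oxo-4H-chromen-6-yl]oxy}benzoic acid | OC(=O)c1ccc(Oc2c(OC(C)C)cc3oc(-c4ccc(OC(C)C)cc4)cc(=O)c3c2OC(C)C)cc1 | intermediate
16 | 4-{[5,7-diisopropoxy-2-(4-isopropoxyphenyl)-4-oxo-4H-chromen-6-yl]oxy}benzoyl chloride | ClC(=O)c1ccc(Oc2c(OC(C)C)cc3oc(-c4ccc(OC(C)C)cc4)cc(=O)c3c2OC(C)C)cc1 | intermediate
17 | 2,6-dihydroxy-4-methoxyacetophenone | COc1cc(O)c(C(C)=O)c(O)c1 | starting material
18 | 1-(2,6-dihydroxy-4-methoxyphenyl)-3-(4-{[5,7-diisopropoxy-2-(4-isopropoxyphenyl)-4-oxo-4H-chromen-6-yl]oxy}phenyl)propane-1,3-dione | COc1cc(O)c(C(=O)CC(=O)c2ccc(Oc3c(OC(C)C)cc4oc(-c5ccc(OC(C)C)cc5)cc(=O)c4c3OC(C)C)cc2)c(O)c1 | intermediate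
19 | 6-{4-(5-hydroxy-7-methoxy-4-oxo-4H-chromen-2-yl)phenoxy}-5,7-diisopropoxy-2-(4-isopropoxyphenyl)-4H-chromen-4-one | COc1cc(O)c2c(=O)cc(-c3ccc(Oc4c(OC(C)C)cc5oc(-c6ccc(OC(C)C)cc6)cc(=O)c5c4OC(C)C)cc3)oc2c1 | intermediate
20 | neocryptomerin | COc1cc(O)c2c(=O)cc(-c3ccc(Oc4c(O)cc5oc(-c6ccc(O)cc6)cc(=O)c5c4O)cc3)oc2c1 | target

**Step count**
Total: 12 steps. Longest linear sequence: 10 steps (steps 1, 2, 3, 4, 7, 8, 9, 10, 11, 12); steps 5 and 6 form the two-step side branch to 11.

**Steps most likely to fail, with fallbacks**

Step 7. The aroylketene may be consumed by self-condensation, the phenol may stay O-acylated without going on to C-acylation, or some Pechmann-type closure to the 4-arylcoumarin and thermal degradation may occur at 240 °C. The fallback builds the pyranone ring of the 6-aryloxy flavone through a chalcone, sets out from 7 and comes back at 15. Friedel–Crafts acetylation of 7 (Ac2O, BF3·OEt2, 0 °C → rt, aqueous work-up) at either of the two equivalent carbons ortho to the hydroxyl should give methyl 4-(3-acetyl-4-hydroxy-2,6-diisopropoxyphenoxy)benzoate F1. Claisen–Schmidt condensation of F1 with commercial 4-isopropoxybenzaldehyde (excess aq. KOH, EtOH, rt, then aq. HCl), which also saponifies the methyl ester, should give 4-{4-hydroxy-3-[(E)-3-(4-isopropoxyphenyl)prop-2-enoyl]-2,6-diisopropoxyphenoxy}benzoic acid F2. Oxidative cyclisation of F2 (cat. I2, DMSO, 120 °C) should then give acid 15, and the same symmetry argument fixes the aryloxy group at C6.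

Step 3. Addition of the hindered, weakly nucleophilic 2,6-dialkoxy-4-formylphenoxide to a fluoride activated only by an ester may be slow, so that ester hydrolysis and aldehyde degradation compete. The fallback replaces SNAr by ligand coupling on hypervalent iodine, sets out from 3 and comes back at 5. Commercial methyl 4-iodobenzoate is oxidised (mCPBA, TsOH·H2O, MeCN) and trapped with 1,3,5-trimethoxybenzene to give [4-(methoxycarbonyl)phenyl](2,4,6-trimethoxyphenyl)iodonium 4-methylbenzenesulfonate F3. Treatment of 3 with F3 (K2CO3, MeCN, 50 °C) should transfer the electron-poor aryl group to the phenoxide oxygen, a metal-free arylation that tolerates di-ortho-substituted phenols, and give 5.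

Step 2. The Lewis acid may cleave a second isopropyl ether, or the site selectivity for the central ether may be poor. The fallback differentiates the C4 oxygen by protection instead of selective cleavage, sets out from 1 and comes back at 3. Benzylation of the most acidic C4 hydroxyl of 1 (BnBr, NaHCO3, cat. NaI, DMF, 40 °C) should give 4-(benzyloxy)-3,5-dihydroxybenzaldehyde F4. Isopropylation of F4 (2-bromopropane, K2CO3, DMF, 70 °C) gives 4-(benzyloxy)-3,5-diisopropoxybenzaldehyde F5. Hydrogenolysis of F5 (H2 at 1 atm, Pd/C, EtOAc, rt, stopped at full conversion to spare the aldehyde) should give 3.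

**Further compounds**
F1 | step 7 | methyl 4-(3-acetyl-4-hydroxy-2,6-diisopropoxyphenoxy)benzoate | COC(=O)c1ccc(Oc2c(OC(C)C)cc(O)c(C(C)=O)c2OC(C)C)cc1
F2 | step 7 | 4-{4-hydroxy-3-[(E)-3-(4-isopropoxyphenyl)prop-2-enoyl]-2,6-diisopropoxyphenoxy}benzoic acid | OC(=O)c1ccc(Oc2c(OC(C)C)cc(O)c(C(=O)/C=C/c3ccc(OC(C)C)cc3)c2OC(C)C)cc1
F3 | step 3 | [4-(methoxycarbonyl)phenyl](2,4,6-trimethoxyphenyl)iodonium 4-methylbenzenesulfonate | COC(=O)c1ccc([I+]c2c(OC)cc(OC)cc2OC)cc1.Cc1ccc(S(=O)(=O)[O-])cc1
F4 | step 2 | 4-(benzyloxy)-3,5-dihydroxybenzaldehyde | O=Cc1cc(O)c(OCc2ccccc2)c(O)c1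
F5 | step 2 | 4-(benzyloxy)-3,5-diisopropoxybenzaldehyde | O=Cc1cc(OC(C)C)c(OCc2ccccc2)c(OC(C)C)c1
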